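In a one-step world, reagent and single-handed catalyst turn each mirror-image substrate at a rate proportional to its own amount, with one shared factor that may sag as it likes. Dividing the two rates and integrating removes that factor: the logarithm of the fraction of left-handed substrate left, over that of the right-handed, stays constant.

in all of them: left-handed substrate 0.053 M; right-handed substrate 0.053 M; free catalyst 0.5 mol%; added ligand 1.2 mM; impurity 0.11 mM

| flask | reagent | remark | time |
|---|---|---|---|
| Saturday's | 0.60 equiv | run made earlier |  |
| Tuesday's | 3.7 equiv | run made earlier |  |
| north-east | 1.10 equiv |  | 15 h |
| south | 4.40 equiv |  | 15 h |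

| run | time / h | right-handed substrate / % | left-handed substrate / % |
|---|---|---|---|
| Saturday's | 0.833 | 49.5 | 46.3 |
| Saturday's | 1.33 | 46.4 | 47.3 |
| Saturday's | 2.00 | 48.7 | 44.5 |
| Saturday's | 3.00 | 49.5 | 40.6 |
| Saturday's | 5.00 | 48.5 | 39.9 |
| Saturday's | 6.00 | 48.9 | 39.9 |
| Saturday's | 10.0 | 47.7 | 37.5 |
| Tuesday's | 0.500 | 44.4 | 35.2 |
| Tuesday's | 1.50 | 45.1 | 22.5 |
| Tuesday's | 3.00 | 42.3 | 16.8 |
| Tuesday's | 5.00 | 40.5 | 13.2 |
| Tuesday's | 6.00 | 39.4 | 11.8 |
| Tuesday's | 8.00 | 36.7 | 7.5 |
| Tuesday's | 10.0 | 37.6 | 5.0 |

(readings scatter by 1 percentage point)
- free catalyst is single-handed; left-handed substrate and right-handed substrate are mirror images of each other, charged as a racemate, each of them at the stated concentration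
- an excess is below zero if the other one leads
* which one finishes higher in excess of right-handed substrate over left-handed substrate among what is left of the two ("neither" within 2 percentage points) (north-east / south / neither)
* excess of right-handed substrate over left-handed substrate among what is left of the two at the end, north-east
* excess of right-handed substrate over left-handed substrate among what is left of the two at the end, south

Tuesday's reading at 8.00 h gives 6.13, the one at 6.00 h gives 6.06 and the last gives 8.08, so scatter reaches that far and I carry the first. This ratio is the selectivity factor: if a fraction f of right-handed substrate is left, f raised to it is left of the left-handed, and the excess is their difference over their sum.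

For progress I take Tuesday's left-handed logarithm per equivalent at its last reading, 0.622. Saturday's is lower, but the new flasks run longer. North-east then keeps 89.4% of its right-handed substrate, an excess of 27.9%; south keeps 64.0%, an excess of 81.6%.

The forecast, noting that “total progress is limited by the charge”, says south, with 25% for north-east and 90% for south, below mine in the first and above it in the second.

The flasks give south, with 29.3% and 89.4%.

    reagent + free catalyst + left-handed substrate → free catalyst + left-handed product (k = 42000 /M²/h)
    reagent + free catalyst + right-handed substrate → free catalyst + right-handed product (k = 6600 /M²/h)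
    free catalyst + added ligand ⇌ idle complex (K = 1900 /M, k = 450 /M/h)
    free catalyst + impurity → spent catalyst (k = 1.80 × 10⁶ /M/h)
    2 free catalyst ⇌ resting dimer (K = 58000 /M, k = 4900 /M/h)

South leads because of its reagent: with the difference in equivalents taken away, so that south holds north-east's charge, it ends at 29.3%, not 89.4%. A south with 3.85 equiv of reagent ends 5 points from this excess. In north-east, 89% of right-handed substrate gives 50.1% of left-handed by the carried factor 6.13, and the flask holds 49%. Read at 10 h, north-east keeps 91% of right-handed substrate, which gives 57.8%, and the flask holds 57%.

The data were generated by integration with constants of no real substance, noise included.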